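**Retrosynthetic overview**

- Target 26 is the symmetric ether of two 2,3,6-tribromo-4,5-dihydroxybenzyl units. It is released by acid from bis-acetonide 25, whose C6 bromines come from electrophilic substitution on tetrabromide 23 at the only remaining ring C–H.
- Feature used: in each benzene ring (C1 = CH2O carbon; C2, C3, C6 = Br; C4, C5 = OH) the adjacent bromines at C2 and C3 sit directly beside the C4/C5 catechol. C3 can therefore be carried as the third oxygen of a gallate ring and exchanged for bromine.
- Key disconnection: the two C2–Br and two C3–Br bonds of 23 come from C2≡C3 arynes. These are released from the bis(2-silylaryl triflate) 18 (C2–SiMe3, C3–OTf) and trapped by bromide, then CBr4.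
- 18 comes from Williamson union of benzyl bromide 14 with benzyl alcohol 12. Both derive from methyl gallate by acetonide formation, O-carbamoylation, ester reduction and carbamate-directed lithiation/silylation at C2.
- Ring order: both benzene rings are bought in methyl gallate. The only rings formed are the two 1,3-dioxole (acetonide) rings in step 1, opened again in step 13; the key step closes no ring.

Key step: step 11

Remark: the target is achiral and has no stereocentre, so no stereocontrol is needed. Protected intermediates are named with benzodioxole locants.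

**Route**

Step 1
Reactants: 1 methyl gallate; 2 2,2-dimethoxypropane
Product: 3 methyl 7-hydroxy-2,2-dimethyl-1,3-benzodioxole-5-carboxylate
Conditions: 2,2-dimethoxypropane, p-TsOH·H2O (cat.), toluene, reflux, MeOH removed over 4 Å molecular sieves
Reagents that add atoms: 2,2-dimethoxypropane, COC(C)(C)OC
Why: Acid-catalysed transketalisation closes a five-membered dioxole only across two neighbouring phenols, and the two possible pairs are symmetry-equivalent, so one mono-acetonide with one free phenol should result.

Step 2
Reactants: 3 methyl 7-hydroxy-2,2-dimethyl-1,3-benzodioxole-5-carboxylate; 4 N,N-diethylcarbamoyl chloride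
Product: 5 methyl 7-(diethylcarbamoyloxy)-2,2-dimethyl-1,3-benzodioxole-5-carboxylate
Conditions: Et2NCOCl, K2CO3, MeCN, reflux
Reagents that add atoms: N,N-diethylcarbamoyl chloride, CCN(CC)C(=O)Cl
Why: O-Carbamoylation of the phenoxide (acyl substitution) installs a strong oxygen-based directing group for ortho-lithiation that has no N–H and tolerates the later alkoxide step.

Step 3
Reactants: 5 methyl 7-(diethylcarbamoyloxy)-2,2-dimethyl-1,3-benzodioxole-5-carboxylate
Product: 6 6-(hydroxymethyl)-2,2-dimethyl-1,3-benzodioxol-4-yl diethylcarbamate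
Conditions: i-Bu2AlH, CH2Cl2, −78 °C; aqueous potassium sodium tartrate
Reagents that add atoms: none
Why: Low-temperature ester reduction with diisobutylaluminium hydride should take the methyl ester to the benzylic alcohol, because the N,N-dialkyl aryl carbamate is a much poorer electrophile and the ketal is inert to hydride.

Step 4
Reactants: 6 6-(hydroxymethyl)-2,2-dimethyl-1,3-benzodioxol-4-yl diethylcarbamate; 7 tert-butyldimethylsilyl chloride
Product: 8 6-({[tert-butyl(dimethyl)silyl]oxy}methyl)-2,2-dimethyl-1,3-benzodioxol-4-yl diethylcarbamate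
Conditions: TBSCl, imidazole, DMF, rt
Reagents that add atoms: tert-butyldimethylsilyl chloride, CC(C)(C)[Si](C)(C)Cl
Why: Silylation of the primary alcohol removes the acidic O–H so that the organolithium step needs no second equivalent of base and forms no alkoxide.

Step 5
Reactants: 8 6-({[tert-butyl(dimethyl)silyl]oxy}methyl)-2,2-dimethyl-1,3-benzodioxol-4-yl diethylcarbamate; 9 chlorotrimethylsilane
Product: 11 6-({[tert-butyl(dimethyl)silyl]oxy}methyl)-2,2-dimethyl-5-(trimethylsilyl)-1,3-benzodioxol-4-yl diethylcarbamate, via C5-aryllithium 10 (not isolated)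
Conditions: sec-butyllithium, TMEDA, THF, −78 °C; then Me3SiCl, −78 °C to rt
Reagents that add atoms: chlorotrimethylsilane, C[Si](C)(C)Cl
Why: Directed ortho-metalation: the carbamate has a single ortho C–H (its other neighbour is the dioxole oxygen-bearing carbon), so lithiation and silyl chloride quench should place silicon between the carbamate and the CH2O arm, and holding −78 °C until the quench suppresses the anionic Fries shift.

Step 6
Reactants: 11 6-({[tert-butyl(dimethyl)silyl]oxy}methyl)-2,2-dimethyl-5-(trimethylsilyl)-1,3-benzodioxol-4-yl diethylcarbamate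
Product: 12 6-(hydroxymethyl)-2,2-dimethyl-5-(trimethylsilyl)-1,3-benzodioxol-4-yl diethylcarbamate
Conditions: Bu4NF, AcOH, THF, 0 °C to rt
Reagents that add atoms: none
Why: Buffered fluoride desilylation cleaves the O–Si bond of the silyl ether, while the aryl C–SiMe3 bond, which has no leaving group beside it at this stage and sees no free alkoxide, should stay intact.

Step 7
Reactants: 12 6-(hydroxymethyl)-2,2-dimethyl-5-(trimethylsilyl)-1,3-benzodioxol-4-yl diethylcarbamate (half of the material); 13 carbon tetrabromide
Product: 14 6-(bromomethyl)-2,2-dimethyl-5-(trimethylsilyl)-1,3-benzodioxol-4-yl diethylcarbamate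
Conditions: CBr4, PPh3, CH2Cl2, 0 °C
Reagents that add atoms: carbon tetrabromide, BrC(Br)(Br)Br
Why: The Appel reaction converts the primary benzylic alcohol to the bromide under neutral conditions that leave the aryl silane, carbamate and ketal untouched.

Step 8
Reactants: 12 6-(hydroxymethyl)-2,2-dimethyl-5-(trimethylsilyl)-1,3-benzodioxol-4-yl diethylcarbamate; 14 6-(bromomethyl)-2,2-dimethyl-5-(trimethylsilyl)-1,3-benzodioxol-4-yl diethylcarbamate
Product: 15 bis{[7-(diethylcarbamoyloxy)-2,2-dimethyl-6-(trimethylsilyl)-1,3-benzodioxol-5-yl]methyl} ether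
Conditions: NaH added last to 12 + 14, Bu4NI (cat.), THF, 0 °C to rt
Reagents that add atoms: none
Why: Williamson ether synthesis (SN2 of the sodium alkoxide on the reactive benzylic bromide); adding the base to the mixture in THF without polar additives keeps the alkoxide short-lived and tightly ion-paired, which should prevent a carbon-to-oxygen silyl shift.

Step 9
Reactants: 15 bis{[7-(diethylcarbamoyloxy)-2,2-dimethyl-6-(trimethylsilyl)-1,3-benzodioxol-5-yl]methyl} ether
Product: 16 bis{[7-hydroxy-2,2-dimethyl-6-(trimethylsilyl)-1,3-benzodioxol-5-yl]methyl} ether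
Conditions: LiAlH4, THF, reflux; aqueous potassium sodium tartrate
Reagents that add atoms: none
Why: Hydride cleavage of the aryl carbamates (acyl C–O scission, with the carbamoyl group reduced to the N-methylamine) frees both hindered phenols; the ketals, the dibenzyl ether and the aryl silanes are inert to LiAlH4.

Step 10
Reactants: 16 bis{[7-hydroxy-2,2-dimethyl-6-(trimethylsilyl)-1,3-benzodioxol-5-yl]methyl} ether; 17 trifluoromethanesulfonic anhydride
Product: 18 bis{[2,2-dimethyl-7-(trifluoromethanesulfonyloxy)-6-(trimethylsilyl)-1,3-benzodioxol-5-yl]methyl} ether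
Conditions: Tf2O, pyridine, CH2Cl2, 0 °C
Reagents that add atoms: trifluoromethanesulfonic anhydride, O=S(=O)(OS(=O)(=O)C(F)(F)F)C(F)(F)F
Why: O-Sulfonylation of the two 2-silylphenols is the standard last step towards 2-silylaryl triflates and should give the twofold aryne precursor.

Step 11
Reactants: 18 bis{[2,2-dimethyl-7-(trifluoromethanesulfonyloxy)-6-(trimethylsilyl)-1,3-benzodioxol-5-yl]methyl} ether; 13 carbon tetrabromide; 19 tetrabutylammonium bromide
Product: 23 bis[(6,7-dibromo-2,2-dimethyl-1,3-benzodioxol-5-yl)methyl] ether, via first-ring aryne 20 (not isolated), via half-converted dibromide silyl triflate 21 (not isolated), via second-ring aryne 22 (not isolated)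
Conditions: KF, 18-crown-6, Bu4NBr (excess), CBr4 (excess), THF, 4 Å molecular sieves, 0 °C to rt, dark
Reagents that add atoms: tetrabutylammonium bromide, CCCC[N+](CCCC)(CCCC)CCCC.[Br-]; carbon tetrabromide, BrC(Br)(Br)Br
Why: Fluoride attacks silicon at C6 of one benzodioxole and triflate departs from C7, giving the C6≡C7 aryne 20 (C2≡C3 in target numbering); the dioxole oxygen on the adjoining carbon C7a polarises the strained triple bond, so bromide should add at the far carbon C6 and leave the σ-aryl anion at C7 next to the C–O dipole, where it takes bromine from CBr4 in a halophilic substitution and expels tribromomethanide (protonated on work-up, or shedding bromide that re-enters the sequence). The same events then run on the second ring through 21 and 22. The closest known reaction type is the 1,2-dihalogenation of arynes from 2-silylaryl triflates (insertion into the I–I bond and three-component halide/halogen-donor additions), applied here to both halves of one substrate. No ring is closed and no stereocentre is formed; since both new substituents are bromine, either sense of bromide addition gives the same product, and the positions are fixed by where silicon and triflate stood, not by electrophilic directing effects. The step requires bromide, not fluoride or tribromomethanide, to capture the aryne and bromine transfer, not protonation, to quench the anion: a large excess of soluble bromide over sparingly soluble fluoride, a dry aprotic ether solvent and excess CBr4 should secure this, and CBr4 is too weak an electrophile to bromodesilylate the C–Si bond or to brominate the free ring C–H.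

Step 12
Reactants: 23 bis[(6,7-dibromo-2,2-dimethyl-1,3-benzodioxol-5-yl)methyl] ether; 24 N-bromosuccinimide
Product: 25 bis[(4,6,7-tribromo-2,2-dimethyl-1,3-benzodioxol-5-yl)methyl] ether
Conditions: NBS, (CF3)2CHOH, rt, dark
Reagents that add atoms: N-bromosuccinimide, O=C1CCC(=O)N1Br
Why: Electrophilic aromatic bromination with hydrogen-bond-activated NBS can only occur at C4, the single ring C–H, which is ortho to a dioxole oxygen; the absence of strong acid and light should spare the ketals and the benzylic C–H bonds.

Step 13
Reactants: 25 bis[(4,6,7-tribromo-2,2-dimethyl-1,3-benzodioxol-5-yl)methyl] ether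
Product: 26 bis(2,3,6-tribromo-4,5-dihydroxybenzyl) ether
Conditions: CF3CO2H/H2O (9:1), 0 °C to rt, evaporation without heating
Reagents that add atoms: none
Why: Acid-catalysed ketal hydrolysis releases both catechols as acetone is lost; the three bromines on each ring disfavour ionisation of the benzylic ether, and low temperature with little water should keep the ether bridge intact.

**Compound list**

1 | methyl gallate | COC(=O)c1cc(O)c(O)c(O)c1 | starting material
2 | 2,2-dimethoxypropane | COC(C)(C)OC | starting material
3 | methyl 7-hydroxy-2,2-dimethyl-1,3-benzodioxole-5-carboxylate | COC(=O)c1cc(O)c2OC(C)(C)Oc2c1 | intermediate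
4 | N,N-diethylcarbamoyl chloride | CCN(CC)C(=O)Cl | starting material
5 | methyl 7-(diethylcarbamoyloxy)-2,2-dimethyl-1,3-benzodioxole-5-carboxylate | COC(=O)c1cc(OC(=O)N(CC)CC)c2OC(C)(C)Oc2c1 | intermediate
6 | 6-(hydroxymethyl)-2,2-dimethyl-1,3-benzodioxol-4-yl diethylcarbamate | OCc1cc(OC(=O)N(CC)CC)c2OC(C)(C)Oc2c1 | intermediate
7 | tert-butyldimethylsilyl chloride | CC(C)(C)[Si](C)(C)Cl | starting material
8 | 6-({[tert-butyl(dimethyl)silyl]oxy}methyl)-2,2-dimethyl-1,3-benzodioxol-4-yl diethylcarbamate | CC(C)(C)[Si](C)(C)OCc1cc(OC(=O)N(CC)CC)c2OC(C)(C)Oc2c1 | intermediate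
9 | chlorotrimethylsilane | C[Si](C)(C)Cl | starting material
10 | C5-aryllithium of 8 (lithium between the carbamate and the CH2OTBS arm) | CC(C)(C)[Si](C)(C)OCc1cc2OC(C)(C)Oc2c(OC(=O)N(CC)CC)c1[Li] | intermediate
11 | 6-({[tert-butyl(dimethyl)silyl]oxy}methyl)-2,2-dimethyl-5-(trimethylsilyl)-1,3-benzodioxol-4-yl diethylcarbamate | CC(C)(C)[Si](C)(C)OCc1cc2OC(C)(C)Oc2c(OC(=O)N(CC)CC)c1[Si](C)(C)C | intermediate
12 | 6-(hydroxymethyl)-2,2-dimethyl-5-(trimethylsilyl)-1,3-benzodioxol-4-yl diethylcarbamate | OCc1cc2OC(C)(C)Oc2c(OC(=O)N(CC)CC)c1[Si](C)(C)C | intermediate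
13 | carbon tetrabromide | BrC(Br)(Br)Br | starting material
14 | 6-(bromomethyl)-2,2-dimethyl-5-(trimethylsilyl)-1,3-benzodioxol-4-yl diethylcarbamate | BrCc1cc2OC(C)(C)Oc2c(OC(=O)N(CC)CC)c1[Si](C)(C)C | intermediate
15 | bis{[7-(diethylcarbamoyloxy)-2,2-dimethyl-6-(trimethylsilyl)-1,3-benzodioxol-5-yl]methyl} ether | CCN(CC)C(=O)Oc1c([Si](C)(C)C)c(COCc3cc4OC(C)(C)Oc4c(OC(=O)N(CC)CC)c3[Si](C)(C)C)cc2OC(C)(C)Oc12 | intermediate
16 | bis{[7-hydroxy-2,2-dimethyl-6-(trimethylsilyl)-1,3-benzodioxol-5-yl]methyl} ether | Oc1c([Si](C)(C)C)c(COCc3cc4OC(C)(C)Oc4c(O)c3[Si](C)(C)C)cc2OC(C)(C)Oc12 | intermediate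
17 | trifluoromethanesulfonic anhydride | O=S(=O)(OS(=O)(=O)C(F)(F)F)C(F)(F)F | starting material
18 | bis{[2,2-dimethyl-7-(trifluoromethanesulfonyloxy)-6-(trimethylsilyl)-1,3-benzodioxol-5-yl]methyl} ether | C[Si](C)(C)c1c(COCc2cc3OC(C)(C)Oc3c(OS(=O)(=O)C(F)(F)F)c2[Si](C)(C)C)cc2OC(C)(C)Oc2c1OS(=O)(=O)C(F)(F)F | intermediate
19 | tetrabutylammonium bromide | CCCC[N+](CCCC)(CCCC)CCCC.[Br-] | starting material
20 | first-ring aryne (one ring C6≡C7 aryne, other ring still silyl triflate) | C[Si](C)(C)c1c(COCC3=CC4=C(OC(C)(C)O4)C#C3)cc2OC(C)(C)Oc2c1OS(=O)(=O)C(F)(F)F | intermediate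
21 | 6-{[(6,7-dibromo-2,2-dimethyl-1,3-benzodioxol-5-yl)methoxy]methyl}-2,2-dimethyl-5-(trimethylsilyl)-1,3-benzodioxol-4-yl trifluoromethanesulfonate | CC1(C)Oc2cc(COCc3cc4OC(C)(C)Oc4c(OS(=O)(=O)C(F)(F)F)c3[Si](C)(C)C)c(Br)c(Br)c2O1 | intermediate
22 | second-ring aryne (one ring vicinal dibromide, other ring C6≡C7 aryne) | CC1(C)Oc2cc(COCC3=CC4=C(OC(C)(C)O4)C#C3)c(Br)c(Br)c2O1 | intermediate
23 | bis[(6,7-dibromo-2,2-dimethyl-1,3-benzodioxol-5-yl)methyl] ether | CC1(C)Oc2cc(COCc3cc4OC(C)(C)Oc4c(Br)c3Br)c(Br)c(Br)c2O1 | intermediate
24 | N-bromosuccinimide | O=C1CCC(=O)N1Br | starting material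
25 | bis[(4,6,7-tribromo-2,2-dimethyl-1,3-benzodioxol-5-yl)methyl] ether | CC1(C)Oc2c(Br)c(COCc3c(Br)c4OC(C)(C)Oc4c(Br)c3Br)c(Br)c(Br)c2O1 | intermediate
26 | bis(2,3,6-tribromo-4,5-dihydroxybenzyl) ether | Oc1c(O)c(Br)c(COCc2c(Br)c(O)c(O)c(Br)c2Br)c(Br)c1Br | target

**Step count**

Total steps: 13. Longest linear sequence: 13 steps (1 to 26; bromide 14 is drawn from the same line as alcohol 12).

**Steps most likely to fail, with fallbacks**

Step 11. Fluoride or tribromomethanide may capture the aryne in place of bromide, the 2-bromoaryl anion may be protonated before bromine transfer, or the second ring may react incompletely. The fallback avoids arynes and sets out from bisphenol 16. Excess NBS in MeCN at 0 °C should effect ipso-bromodesilylation at C6 and bromination of the C4–H para to the phenol in both rings, giving bis[(4,6-dibromo-7-hydroxy-2,2-dimethyl-1,3-benzodioxol-5-yl)methyl] ether F1. Tf2O and pyridine would convert this to bis{[4,6-dibromo-2,2-dimethyl-7-(trifluoromethanesulfonyloxy)-1,3-benzodioxol-5-yl]methyl} ether F2. Palladium-catalysed triflate-to-bromide exchange (Pd2(dba)3, t-BuBrettPhos, KBr, toluene, 100 °C) would then return to the route at 25, so that step 12 is not needed.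

Step 12. Substitution on a ring already carrying two bromines may be slow, leaving partly brominated material, and forcing it may start radical bromination at the benzylic ether carbons. The fallback sets out from 23 and reverses the order of the last two operations. CF3CO2H/H2O removes the acetonides to give bis(2,3-dibromo-4,5-dihydroxybenzyl) ether F3. Its free catechol is far more reactive, so two equivalents of NBS in MeCN at 0 °C should brominate C6, ortho to the C5 hydroxyl, in both rings and arrive directly at 26.

Step 13. Once the C4 hydroxyl is free, acid may ionise the para-hydroxybenzyl ether and water may then cut the ether bridge. The fallback sets out from 25 and accepts this cleavage. Warm CF3CO2H/H2O with more water drives hydrolysis through to 3,4,6-tribromo-5-(hydroxymethyl)benzene-1,2-diol F4. Acid-catalysed dehydrative self-etherification (p-TsOH cat., anhydrous MeCN, 4 Å molecular sieves) then rebuilds the symmetric ether and comes back at 26. Every ring position of F4 is substituted, so the benzylic cation cannot be taken up by ring carbon.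

**Further compounds**

F1 | step 11 | bis[(4,6-dibromo-7-hydroxy-2,2-dimethyl-1,3-benzodioxol-5-yl)methyl] ether | Oc1c(Br)c(COCc3c(Br)c4OC(C)(C)Oc4c(O)c3Br)c(Br)c2OC(C)(C)Oc12
F2 | step 11 | bis{[4,6-dibromo-2,2-dimethyl-7-(trifluoromethanesulfonyloxy)-1,3-benzodioxol-5-yl]methyl} ether | O=S(=O)(Oc1c(Br)c(COCc3c(Br)c4OC(C)(C)Oc4c(OS(=O)(=O)C(F)(F)F)c3Br)c(Br)c2OC(C)(C)Oc12)C(F)(F)F
F3 | step 12 | bis(2,3-dibromo-4,5-dihydroxybenzyl) ether | Oc1cc(COCc2cc(O)c(O)c(Br)c2Br)c(Br)c(Br)c1O
F4 | step 13 | 3,4,6-tribromo-5-(hydroxymethyl)benzene-1,2-diol | OCc1c(Br)c(Br)c(O)c(O)c1Br
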